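Everything rests on breaking the C5–C6 bond (ring A: C1–C5 and C10; ring B: C5–C10; C11 on C9). Ring A hides a 1,4-dicarbonyl pattern: the ring B ketone carbon C6 is attached to C5, the β-carbon of the C3 carbonyl, and C10, the quaternary carbon with the angular methyl, lies opposite C3. Read backwards, ring A is a 4,4-disubstituted cyclohexa-2,5-dienone and C6 an acyl anion. One carbene-catalysed Stetter addition closes ring B, installs the C6 ketone and fixes C10 and C5. The precursor is the 4-methyl-4-(4-oxobutyl) dienone carrying an (R)-silyloxymethyl arm on C9, so C11 arrives before ring B exists.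

Key step: step 9

Remarks on the chemistry
- Locants C1–C11 are those defined above. TBDPS = tert-butyldiphenylsilyl, TBS = tert-butyldimethylsilyl.
- (E)-But-2-ene-1,4-diol is taken to be purchasable.
- C10 in 6, 7, 9 and 10, C4 in 15 and C8 in 24 are formed without control; all are erased or made non-stereogenic later, so these compounds are carried as mixtures at those centres.
- The sense of induction in steps 3 and 9 is set by choosing the catalyst antipode; the configurations written are those the target requires.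
- The C8 methyl is deliberately left out of the tether, because a C8 stereocentre would add a second, uncontrolled bias to the arm selection of step 9.

Step 1
Reactants: 1 (E)-but-2-ene-1,4-diol
Product: 2 (E)-4-(tert-butyldiphenylsilyloxy)but-2-en-1-ol
Conditions: NaH (1.0 equiv), THF, 0 °C; TBDPSCl (1.0 equiv), 0 °C → rt
Reagents that add atoms: tert-butyldiphenylsilyl chloride, CC(C)(C)[Si](Cl)(c1ccccc1)c1ccccc1
Why: O-silylation of the mono-sodium alkoxide of a symmetric diol, which with one equivalent of base is silylated once so that the second hydroxyl stays free.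

Step 2
Reactants: 2 (E)-4-(tert-butyldiphenylsilyloxy)but-2-en-1-ol
Product: 3 (E)-4-(tert-butyldiphenylsilyloxy)but-2-enyl methyl carbonate
Conditions: ClCO2Me, pyridine, CH2Cl2, 0 °C
Reagents that add atoms: methyl chloroformate, COC(=O)Cl
Why: Acylation of the primary allylic alcohol with a chloroformate gives the carbonate leaving group needed for metal-catalysed allylic substitution.

Step 3
Reactants: 3 (E)-4-(tert-butyldiphenylsilyloxy)but-2-enyl methyl carbonate; 4 dimethyl 2-methylpropanedioate
Product: 5 dimethyl 2-[(2R)-1-(tert-butyldiphenylsilyloxy)but-3-en-2-yl]-2-methylpropanedioate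
Conditions: [Ir(cod)Cl]2 (2 mol%), BINOL-derived N,N-bis(1-phenylethyl)phosphoramidite (4 mol%, antipode giving 2R), TBD (8 mol%), THF, 50 °C
Reagents that add atoms: none
Why: Iridium-catalysed asymmetric allylic alkylation, in which the allyl–iridium complex formed by loss of methyl carbonate is attacked by the methylmalonate anion at its substituted terminus and the ligand fixes the face so that the future C9 is formed as (R).

Step 4
Reactants: 5 dimethyl 2-[(2R)-1-(tert-butyldiphenylsilyloxy)but-3-en-2-yl]-2-methylpropanedioate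
Product: 6 methyl (3R)-3-[(tert-butyldiphenylsilyloxy)methyl]-2-methylpent-4-enoate (both C2 epimers)
Conditions: LiCl, H2O, DMSO, 150 °C
Reagents that add atoms: none
Why: Krapcho dealkoxycarbonylation, in which chloride demethylates one of the geminal esters and the carboxylate loses CO2, leaving the C9 centre untouched because it is not acidic.

Step 5
Reactants: 6 methyl (3R)-3-[(tert-butyldiphenylsilyloxy)methyl]-2-methylpent-4-enoate
Product: 7 (3R)-3-[(tert-butyldiphenylsilyloxy)methyl]-2-methylpent-4-enal (both C2 epimers)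
Conditions: i-Bu2AlH (1.1 equiv), CH2Cl2, −78 °C; aq. potassium sodium tartrate
Reagents that add atoms: none
Why: Partial reduction of an α-branched ester, whose tetrahedral aluminium hemiacetal survives at −78 °C and releases the aldehyde only on work-up.

Step 6
Reactants: 7 (3R)-3-[(tert-butyldiphenylsilyloxy)methyl]-2-methylpent-4-enal; 8 but-3-en-2-one
Product: 10 4-[(2R)-1-(tert-butyldiphenylsilyloxy)but-3-en-2-yl]-4-methylcyclohex-2-en-1-one (both C4 epimers), via keto aldehyde 9 (not isolated)
Conditions: 8 (1.5 equiv), pyrrolidine (30 mol%), AcOH (30 mol%), toluene, 50 °C; then KOH (20 mol%), MeOH, 40 °C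
Reagents that add atoms: none
Why: Robinson annulation, in which the enamine of the α-branched aldehyde adds to the vinyl ketone to build the quaternary carbon and intramolecular aldol condensation of the methyl ketone onto the aldehyde closes the cyclohexenone.

Step 7
Reactants: 10 4-[(2R)-1-(tert-butyldiphenylsilyloxy)but-3-en-2-yl]-4-methylcyclohex-2-en-1-one
Product: 11 4-[(2R)-1-(tert-butyldiphenylsilyloxy)but-3-en-2-yl]-4-methylcyclohexa-2,5-dien-1-one
Conditions: DDQ (1.5 equiv), 1,4-dioxane, 100 °C
Reagents that add atoms: none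
Why: Quinone dehydrogenation of a 4,4-disubstituted cyclohexenone through its dienol, which can only give the cross-conjugated dienone and thereby makes the ring carbon (future C10) non-stereogenic.

Step 8
Reactants: 11 4-[(2R)-1-(tert-butyldiphenylsilyloxy)but-3-en-2-yl]-4-methylcyclohexa-2,5-dien-1-one
Product: 12 (4R)-5-(tert-butyldiphenylsilyloxy)-4-(1-methyl-4-oxocyclohexa-2,5-dien-1-yl)pentanal
Conditions: Rh(acac)(CO)2 (1 mol%), BiPhePhos (2 mol%), CO/H2 (1:1, 10 bar), toluene, 60 °C
Reagents that add atoms: carbon monoxide, [C-]#[O+]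
Why: Linear-selective hydroformylation of the only terminal alkene by a bulky bisphosphite rhodium hydride, the electron-poor 1,2-disubstituted dienone alkenes being far slower to insert.

Step 9
Reactants: 12 (4R)-5-(tert-butyldiphenylsilyloxy)-4-(1-methyl-4-oxocyclohexa-2,5-dien-1-yl)pentanal
Product: 13 cis-fused (5S,9R,10S)-9-[(tert-butyldiphenylsilyloxy)methyl]-10-methyldecal-1-ene-3,6-dione
Conditions: aminoindanol-derived N-C6F5 triazolium tetrafluoroborate (20 mol%, antipode giving 10S), KN(SiMe3)2 (20 mol%), toluene, 23 °C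
Reagents that add atoms: none
Why: The carbene adds to the C6 aldehyde and proton transfer gives the enaminol acyl-anion equivalent, whose C6 adds in conjugate fashion to C5 of one enone arm before tautomerisation and loss of the carbene release the 1,4-diketone. The closest known reaction type is the chiral-triazolium-catalysed intramolecular Stetter desymmetrisation of 4,4-disubstituted cyclohexa-2,5-dienones. Ring B closes in the 6-exo-trig mode. C10 becomes stereogenic through the choice of enone arm, which the chiral carbene controls, and C5 is set by the tether, which can only reach the ring face it is attached to, so H5 ends up cis to the C10 methyl. The selectivity needed is arm selection: the (R) centre at C9 makes the two arms diastereotopic, and in the chair-like closure the required arm is expected to place the silyloxymethyl group axial, at a cost of about one gauche interaction, so the catalyst antipode is chosen to override this modest bias. Because C9 is already enantiopure, addition to the other arm would give a separable diastereomer and not the enantiomer.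

Step 10
Reactants: 13 cis-fused (5S,9R,10S)-9-[(tert-butyldiphenylsilyloxy)methyl]-10-methyldecal-1-ene-3,6-dione
Product: 14 cis-fused (5S,9R,10S)-9-[(tert-butyldiphenylsilyloxy)methyl]-6,6-(ethylenedioxy)-10-methyldecal-1-en-3-one
Conditions: Me3SiOCH2CH2OSiMe3 (2 equiv), Me3SiOTf (5 mol%), CH2Cl2, −78 → −20 °C
Reagents that add atoms: 1,2-bis(trimethylsilyloxy)ethane, C[Si](C)(C)OCCO[Si](C)(C)C
Why: Acetalisation under aprotic silyl-transfer conditions, which converts the saturated C6 ketone much faster than the conjugated C3 carbonyl and does not enolise C5.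

Step 11
Reactants: 14 cis-fused (5S,9R,10S)-9-[(tert-butyldiphenylsilyloxy)methyl]-6,6-(ethylenedioxy)-10-methyldecal-1-en-3-one
Product: 16 cis-fused (5R,9R,10S)-9-[(tert-butyldiphenylsilyloxy)methyl]-6,6-(ethylenedioxy)-4,4,10-trimethyldecal-1-en-3-one, via monomethyl enone 15 (not isolated)
Conditions: KOt-Bu (3 equiv), MeI (6 equiv), THF/t-BuOH, 0 °C → rt
Reagents that add atoms: iodomethane, CI
Why: Exhaustive α′-alkylation of an enone whose only enolisable position is C4 (C10 is quaternary and C2 is vinylic), so the cross-conjugated potassium enolate is methylated twice at C4.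

Step 12
Reactants: 16 cis-fused (5R,9R,10S)-9-[(tert-butyldiphenylsilyloxy)methyl]-6,6-(ethylenedioxy)-4,4,10-trimethyldecal-1-en-3-one
Product: 17 cis-fused (5R,9R,10S)-9-[(tert-butyldiphenylsilyloxy)methyl]-6,6-(ethylenedioxy)-4,4,10-trimethyldecalin-3-one
Conditions: H2 (1 atm), 10% Pd/C, EtOAc, rt
Reagents that add atoms: none
Why: Heterogeneous hydrogenation of the only C=C bond (C1=C2), which has served to restrict enolisation to C4 and is no longer needed.

Step 13
Reactants: 17 cis-fused (5R,9R,10S)-9-[(tert-butyldiphenylsilyloxy)methyl]-6,6-(ethylenedioxy)-4,4,10-trimethyldecalin-3-one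
Product: 18 cis-fused (3S,5R,9R,10S)-9-[(tert-butyldiphenylsilyloxy)methyl]-6,6-(ethylenedioxy)-4,4,10-trimethyldecalin-3-ol
Conditions: NaBH4, MeOH/THF, 0 °C
Reagents that add atoms: none
Why: Borohydride reduction in which hydride should reach C3 from the convex face of the cis-fused bicycle (the face of the C10 methyl), because ring B with its C6 dioxolane lies under the other face, giving the 3S alcohol with the hydroxyl trans to the C10 methyl.

Step 14
Reactants: 18 cis-fused (3S,5R,9R,10S)-9-[(tert-butyldiphenylsilyloxy)methyl]-6,6-(ethylenedioxy)-4,4,10-trimethyldecalin-3-ol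
Product: 19 cis-fused (3S,5R,9R,10S)-3-(tert-butyldimethylsilyloxy)-9-[(tert-butyldiphenylsilyloxy)methyl]-6,6-(ethylenedioxy)-4,4,10-trimethyldecalin
Conditions: t-BuMe2SiOTf, 2,6-lutidine, CH2Cl2, 0 °C → rt
Reagents that add atoms: tert-butyldimethylsilyl trifluoromethanesulfonate, CC(C)(C)[Si](C)(C)OS(=O)(=O)C(F)(F)F
Why: Silylation of a hindered secondary alcohol with a silyl triflate and a non-nucleophilic base, which keeps O3 from adding across to C6 as a bridged hemiketal once that ketone is unmasked.

Step 15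
Reactants: 19 cis-fused (3S,5R,9R,10S)-3-(tert-butyldimethylsilyloxy)-9-[(tert-butyldiphenylsilyloxy)methyl]-6,6-(ethylenedioxy)-4,4,10-trimethyldecalin
Product: 21 trans-fused (3S,5S,9R,10S)-3-(tert-butyldimethylsilyloxy)-9-[(tert-butyldiphenylsilyloxy)methyl]-4,4,10-trimethyldecalin-6-one, via cis-fused ketone 20 (not isolated)
Conditions: 1 M HCl, THF, rt; then KOt-Bu (0.3 equiv), t-BuOH/THF, rt
Reagents that add atoms: water, O
Why: Acetal hydrolysis followed by base-mediated enolisation toward C5, where the cis-fused ketone must either put C6 and the 3-silyloxy group in a 1,3-diaxial relationship or place the quaternary C4 axial on ring B, so the trans-fused ketone (H5 anti to the C10 methyl) should be the thermodynamic epimer.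

Step 16
Reactants: 21 trans-fused (3S,5S,9R,10S)-3-(tert-butyldimethylsilyloxy)-9-[(tert-butyldiphenylsilyloxy)methyl]-4,4,10-trimethyldecalin-6-one
Product: 23 trans-fused (3S,5S,9R,10S)-3-(tert-butyldimethylsilyloxy)-9-[(tert-butyldiphenylsilyloxy)methyl]-4,4,10-trimethyldecal-7-en-6-one, via trimethylsilyl enol ether 22 (not isolated)
Conditions: LiN(SiMe3)2, Me3SiCl, THF, −78 °C; then Pd(OAc)2 (1.1 equiv), MeCN, rt
Reagents that add atoms: none
Why: Saegusa–Ito oxidation, in which kinetic deprotonation takes the C7 methylene and not the C5 methine flanked by two quaternary carbons, and divalent palladium turns the silyl enol ether into the C7=C8 enone.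

Step 17
Reactants: 23 trans-fused (3S,5S,9R,10S)-3-(tert-butyldimethylsilyloxy)-9-[(tert-butyldiphenylsilyloxy)methyl]-4,4,10-trimethyldecal-7-en-6-one
Product: 25 trans-fused (3S,5S,9R,10S)-3-(tert-butyldimethylsilyloxy)-9-[(tert-butyldiphenylsilyloxy)methyl]-4,4,8,10-tetramethyldecal-7-en-6-one, via trimethylsilyl enol ether 24 (not isolated)
Conditions: Me2CuLi (from MeLi and CuI), Me3SiCl, THF, −78 °C; then Pd(OAc)2 (1.1 equiv), MeCN, rt
Reagents that add atoms: lithium dimethylcuprate, [Li+].C[Cu-]C
Why: Cuprate conjugate addition to C8 with silyl trapping of the enolate, followed by a second Saegusa–Ito oxidation that restores C7=C8 and removes the transient C8 stereocentre.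

Step 18
Reactants: 25 trans-fused (3S,5S,9R,10S)-3-(tert-butyldimethylsilyloxy)-9-[(tert-butyldiphenylsilyloxy)methyl]-4,4,8,10-tetramethyldecal-7-en-6-one
Product: 26 (3S,5S,9R,10S)-3-hydroxy-9-(hydroxymethyl)-4,4,8,10-tetramethyldecal-7-en-6-one
Conditions: HF·pyridine, pyridine, THF, 0 → 40 °C
Reagents that add atoms: none
Why: Fluoride cleavage of both silyl ethers under non-basic conditions, which avoids deprotonation at C9, the γ-position of the enone.

Step 19
Reactants: 26 (3S,5S,9R,10S)-3-hydroxy-9-(hydroxymethyl)-4,4,8,10-tetramethyldecal-7-en-6-one; 27 7-hydroxy-2H-chromen-2-one (umbelliferone)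
Product: 28 ferocaulidin
Conditions: PPh3, DIAD, THF, 0 °C → rt
Reagents that add atoms: none
Why: Mitsunobu etherification, in which the primary C11 alcohol is activated as its oxyphosphonium ion and displaced by the acidic phenol, while the hindered axial C3 alcohol next to the gem-dimethyl group should not react.

Compound list
1 | (E)-but-2-ene-1,4-diol | OC/C=C/CO | starting material
2 | (E)-4-(tert-butyldiphenylsilyloxy)but-2-en-1-ol | OC/C=C/CO[Si](C(C)(C)C)(c1ccccc1)c1ccccc1 | intermediate
3 | (E)-4-(tert-butyldiphenylsilyloxy)but-2-enyl methyl carbonate | COC(=O)OC/C=C/CO[Si](C(C)(C)C)(c1ccccc1)c1ccccc1 | intermediate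
4 | dimethyl 2-methylpropanedioate | COC(=O)C(C)C(=O)OC | starting material
5 | dimethyl 2-[(2R)-1-(tert-butyldiphenylsilyloxy)but-3-en-2-yl]-2-methylpropanedioate | C=C[C@@H](CO[Si](C(C)(C)C)(c1ccccc1)c1ccccc1)C(C)(C(=O)OC)C(=O)OC | intermediate
6 | methyl (3R)-3-[(tert-butyldiphenylsilyloxy)methyl]-2-methylpent-4-enoate (both C2 epimers) | C=C[C@@H](CO[Si](C(C)(C)C)(c1ccccc1)c1ccccc1)C(C)C(=O)OC | intermediate
7 | (3R)-3-[(tert-butyldiphenylsilyloxy)methyl]-2-methylpent-4-enal (both C2 epimers) | C=C[C@@H](CO[Si](C(C)(C)C)(c1ccccc1)c1ccccc1)C(C)C=O | intermediate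
8 | but-3-en-2-one | CC(=O)C=C | starting material
9 | 2-[(2R)-1-(tert-butyldiphenylsilyloxy)but-3-en-2-yl]-2-methyl-5-oxohexanal (both C2 epimers; not isolated) | C=C[C@@H](CO[Si](C(C)(C)C)(c1ccccc1)c1ccccc1)C(C)(C=O)CCC(C)=O | intermediate
10 | 4-[(2R)-1-(tert-butyldiphenylsilyloxy)but-3-en-2-yl]-4-methylcyclohex-2-en-1-one (both C4 epimers) | C=C[C@@H](CO[Si](C(C)(C)C)(c1ccccc1)c1ccccc1)C1(C)C=CC(=O)CC1 | intermediate
11 | 4-[(2R)-1-(tert-butyldiphenylsilyloxy)but-3-en-2-yl]-4-methylcyclohexa-2,5-dien-1-one | C=C[C@@H](CO[Si](C(C)(C)C)(c1ccccc1)c1ccccc1)C1(C)C=CC(=O)C=C1 | intermediate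
12 | (4R)-5-(tert-butyldiphenylsilyloxy)-4-(1-methyl-4-oxocyclohexa-2,5-dien-1-yl)pentanal (key-step precursor) | O=CCC[C@@H](CO[Si](C(C)(C)C)(c1ccccc1)c1ccccc1)C1(C)C=CC(=O)C=C1 | intermediate
13 | cis-fused (5S,9R,10S)-9-[(tert-butyldiphenylsilyloxy)methyl]-10-methyldecal-1-ene-3,6-dione (key-step product) | O=C1CC[C@@H](CO[Si](C(C)(C)C)(c3ccccc3)c3ccccc3)[C@]2(C)C=CC(=O)C[C@H]12 | intermediate
14 | cis-fused (5S,9R,10S)-9-[(tert-butyldiphenylsilyloxy)methyl]-6,6-(ethylenedioxy)-10-methyldecal-1-en-3-one | C12(OCCO1)CC[C@@H](CO[Si](C(C)(C)C)(c3ccccc3)c3ccccc3)[C@]3(C)C=CC(=O)C[C@H]23 | intermediate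
15 | cis-fused (5S,9R,10S)-9-[(tert-butyldiphenylsilyloxy)methyl]-6,6-(ethylenedioxy)-4,10-dimethyldecal-1-en-3-one (both C4 epimers; not isolated) | C12(OCCO1)CC[C@@H](CO[Si](C(C)(C)C)(c3ccccc3)c3ccccc3)[C@]3(C)C=CC(=O)C(C)[C@H]23 | intermediate
16 | cis-fused (5R,9R,10S)-9-[(tert-butyldiphenylsilyloxy)methyl]-6,6-(ethylenedioxy)-4,4,10-trimethyldecal-1-en-3-one | C12(OCCO1)CC[C@@H](CO[Si](C(C)(C)C)(c3ccccc3)c3ccccc3)[C@]3(C)C=CC(=O)C(C)(C)[C@H]23 | intermediate
17 | cis-fused (5R,9R,10S)-9-[(tert-butyldiphenylsilyloxy)methyl]-6,6-(ethylenedioxy)-4,4,10-trimethyldecalin-3-one | C12(OCCO1)CC[C@@H](CO[Si](C(C)(C)C)(c3ccccc3)c3ccccc3)[C@]3(C)CCC(=O)C(C)(C)[C@H]23 | intermediate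
18 | cis-fused (3S,5R,9R,10S)-9-[(tert-butyldiphenylsilyloxy)methyl]-6,6-(ethylenedioxy)-4,4,10-trimethyldecalin-3-ol | C12(OCCO1)CC[C@@H](CO[Si](C(C)(C)C)(c3ccccc3)c3ccccc3)[C@]3(C)CC[C@H](O)C(C)(C)[C@H]23 | intermediate
19 | cis-fused (3S,5R,9R,10S)-3-(tert-butyldimethylsilyloxy)-9-[(tert-butyldiphenylsilyloxy)methyl]-6,6-(ethylenedioxy)-4,4,10-trimethyldecalin | C12(OCCO1)CC[C@@H](CO[Si](C(C)(C)C)(c3ccccc3)c3ccccc3)[C@]3(C)CC[C@H](O[Si](C)(C)C(C)(C)C)C(C)(C)[C@H]23 | intermediate
20 | cis-fused (3S,5R,9R,10S)-3-(tert-butyldimethylsilyloxy)-9-[(tert-butyldiphenylsilyloxy)methyl]-4,4,10-trimethyldecalin-6-one (not isolated) | O=C1CC[C@@H](CO[Si](C(C)(C)C)(c3ccccc3)c3ccccc3)[C@]2(C)CC[C@H](O[Si](C)(C)C(C)(C)C)C(C)(C)[C@H]12 | intermediate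
21 | trans-fused (3S,5S,9R,10S)-3-(tert-butyldimethylsilyloxy)-9-[(tert-butyldiphenylsilyloxy)methyl]-4,4,10-trimethyldecalin-6-one | O=C1CC[C@@H](CO[Si](C(C)(C)C)(c3ccccc3)c3ccccc3)[C@]2(C)CC[C@H](O[Si](C)(C)C(C)(C)C)C(C)(C)[C@@H]12 | intermediate
22 | trans-fused (3S,5S,9R,10S)-3-(tert-butyldimethylsilyloxy)-9-[(tert-butyldiphenylsilyloxy)methyl]-4,4,10-trimethyl-6-(trimethylsilyloxy)decal-6-ene (not isolated) | C[Si](C)(C)OC1=CC[C@@H](CO[Si](C(C)(C)C)(c3ccccc3)c3ccccc3)[C@]2(C)CC[C@H](O[Si](C)(C)C(C)(C)C)C(C)(C)[C@@H]12 | intermediate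
23 | trans-fused (3S,5S,9R,10S)-3-(tert-butyldimethylsilyloxy)-9-[(tert-butyldiphenylsilyloxy)methyl]-4,4,10-trimethyldecal-7-en-6-one | O=C1C=C[C@@H](CO[Si](C(C)(C)C)(c3ccccc3)c3ccccc3)[C@]2(C)CC[C@H](O[Si](C)(C)C(C)(C)C)C(C)(C)[C@@H]12 | intermediate
24 | trans-fused (3S,5S,9R,10S)-3-(tert-butyldimethylsilyloxy)-9-[(tert-butyldiphenylsilyloxy)methyl]-4,4,8,10-tetramethyl-6-(trimethylsilyloxy)decal-6-ene (both C8 epimers; not isolated) | C[Si](C)(C)OC1=CC(C)[C@@H](CO[Si](C(C)(C)C)(c3ccccc3)c3ccccc3)[C@]2(C)CC[C@H](O[Si](C)(C)C(C)(C)C)C(C)(C)[C@@H]12 | intermediate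
25 | trans-fused (3S,5S,9R,10S)-3-(tert-butyldimethylsilyloxy)-9-[(tert-butyldiphenylsilyloxy)methyl]-4,4,8,10-tetramethyldecal-7-en-6-one | O=C1C=C(C)[C@@H](CO[Si](C(C)(C)C)(c3ccccc3)c3ccccc3)[C@]2(C)CC[C@H](O[Si](C)(C)C(C)(C)C)C(C)(C)[C@@H]12 | intermediate
26 | (3S,5S,9R,10S)-3-hydroxy-9-(hydroxymethyl)-4,4,8,10-tetramethyldecal-7-en-6-one | O=C1C=C(C)[C@@H](CO)[C@]2(C)CC[C@H](O)C(C)(C)[C@@H]12 | intermediate
27 | 7-hydroxy-2H-chromen-2-one (umbelliferone) | O=c1ccc2ccc(O)cc2o1 | starting material
28 | ferocaulidin, (3S,5S,9R,10S)-3-hydroxy-4,4,8,10-tetramethyl-9-[(2-oxo-2H-chromen-7-yloxy)methyl]decal-7-en-6-one | O=C1C=C(C)[C@@H](COc3ccc4ccc(=O)oc4c3)[C@]2(C)CC[C@H](O)C(C)(C)[C@@H]12 | target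

Total step count: 19
Longest linear sequence: 19 steps (1 to 28); umbelliferone 27 enters in the last step.

Steps most likely to fail

Step 9. The enolisable aliphatic aldehyde may be consumed by aldol or benzoin pathways before the six-membered ring closes, or the carbene may fail to override the tether's preference so that addition to the other enone arm prevails. The fallback replaces carbene catalysis by a reductive carbonyl–enone coupling and sets out from 12. SmI2 (2.2 equiv) with t-BuOH in THF at −78 °C would join C6 to C5 and should give the cis-fused hydroxy enone (5S,9R,10S)-9-[(tert-butyldiphenylsilyloxy)methyl]-6-hydroxy-10-methyldecal-1-en-3-one F1. Oxidation of the secondary alcohol (TEMPO cat., PhI(OAc)2, CH2Cl2) comes back to the route at 13. In this variant the choice of enone arm rests on the C9 centre alone, so the two cis-fused diastereomers would have to be separated at F1.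

Step 19. Substitution at the β-branched C11 may be slow, so that the oxyphosphonium ion eliminates toward C9, the γ-position of the enone, and the exocyclic diene forms in place of the ether. The fallback forms the aryl–oxygen bond instead of the C11–oxygen bond and sets out from 26 and 27. Umbelliferone 27 would be converted with Tf2O and pyridine into 2-oxo-2H-chromen-7-yl trifluoromethanesulfonate F2. Palladium-catalysed C–O cross-coupling of the primary alcohol of 26 with F2 (Pd2(dba)3, di-tert-butyl(2′,4′,6′-triisopropyl-3,6-dimethoxybiphenyl-2-yl)phosphine, Cs2CO3, toluene, 80 °C) comes back to the route at 28; the hindered C3 alcohol should not couple.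

Step 6. The conjugate addition has to create a quaternary carbon next to the branched C9 and may stall, leaving the vinyl ketone to oligomerise and the aldehyde to self-condense. The fallback builds the quaternary carbon by ester enolate alkylation and sets out from 6. Deprotonation with LiN(i-Pr)2 (THF, −78 °C) and alkylation with 2-(2-bromoethyl)-2-methyl-1,3-dioxolane (DMPU, −78 → 0 °C) would give methyl (3R)-3-[(tert-butyldiphenylsilyloxy)methyl]-2-methyl-2-[2-(2-methyl-1,3-dioxolan-2-yl)ethyl]pent-4-enoate F3. Reduction with i-Bu2AlH at −78 °C would give (3R)-3-[(tert-butyldiphenylsilyloxy)methyl]-2-methyl-2-[2-(2-methyl-1,3-dioxolan-2-yl)ethyl]pent-4-enal F4. Aqueous HCl in THF would unmask the methyl ketone (this is keto aldehyde 9), and KOH in MeOH would close the ring by aldol condensation, coming back to the route at 10.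

Further compounds
F1 | step 9 | (5S,9R,10S)-9-[(tert-butyldiphenylsilyloxy)methyl]-6-hydroxy-10-methyldecal-1-en-3-one (cis-fused; both C6 epimers) | OC1CC[C@@H](CO[Si](C(C)(C)C)(c3ccccc3)c3ccccc3)[C@]2(C)C=CC(=O)C[C@H]12
F2 | step 19 | 2-oxo-2H-chromen-7-yl trifluoromethanesulfonate | O=c1ccc2ccc(OS(=O)(=O)C(F)(F)F)cc2o1
F3 | step 6 | methyl (3R)-3-[(tert-butyldiphenylsilyloxy)methyl]-2-methyl-2-[2-(2-methyl-1,3-dioxolan-2-yl)ethyl]pent-4-enoate (both C2 epimers) | C=C[C@@H](CO[Si](C(C)(C)C)(c1ccccc1)c1ccccc1)C(C)(CCC1(C)OCCO1)C(=O)OC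
F4 | step 6 | (3R)-3-[(tert-butyldiphenylsilyloxy)methyl]-2-methyl-2-[2-(2-methyl-1,3-dioxolan-2-yl)ethyl]pent-4-enal (both C2 epimers) | C=C[C@@H](CO[Si](C(C)(C)C)(c1ccccc1)c1ccccc1)C(C)(CCC1(C)OCCO1)C=O
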